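**Retrosynthetic overview** (eunicellane numbering: ring perimeter C1–C14, ether O on C2/C9, lactone C3–O–C17(=O)–C15)

1. Late disconnections: the C11 butanoate (acylation), the seven-membered lactone (Wolff rearrangement of a C14 2-diazopropanoyl group, the ketene being caught by C3–OH), and the C11 methyl carbinol (MeMgBr on a C11 ketone).
2. Key disconnection: the tetrahydrofuran O–C2–C1–C10–C9 is cut at O–C9 and C1–C10. The oxygen sits on C2 and C9, which lie 1,8 across the C1–C14 perimeter, with C1 and C10 as their neighbours, so this one cut unravels cyclohexane, tetrahydrofuran, oxonene and ten-membered ring into a 14-membered cembrane-type carbocycle, copying the presumed cembrane → eunicellane C1–C10 biogenesis.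
3. Two temporary carbonyl groups make this good chemistry: a C11 ketone (enone C9=C10, so C9 is electrophilic and C10 becomes nucleophilic) and a C14 propanoyl group (enone C1=C14, so C1 is electrophilic). A C2 alkoxide then triggers a transannular oxa-Michael/Michael cascade; the ketone later takes the C11 methyl and the propanoyl group is rearranged into C15/C17.
4. The macrocycle comes from ring-closing metathesis (C9=C10) after a Horner–Wadsworth–Emmons union (C1=C14) of a C1–C9 aldehyde (C2/C3 from (S)-glycerate by chelate-controlled addition, Z-C6=C7 from 2,3-dihydrofuran) with a C10–C14 ketophosphonate (from acrolein).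
5. Ring order: 14-membered carbocycle → in one step tetrahydrofuran + cyclohexane (which define the oxonene and the ten-membered ring) → seven-membered lactone.

Key step: step 13

Remark: the SMILES is read as (1S,2S,3S,6Z,9S,10R,11R,14R,15R); 16 is racemic at the phosphonate carbon (destroyed in step 10), and 17 and 18 are carried as mixtures at the carbinol that step 11 oxidises.

**Route**

Step 1
Reactants: 1 2,3-dihydrofuran
Product: 3 (3Z)-4-methylhepta-3,6-dien-1-ol, via 5-lithio-2,3-dihydrofuran 2 (not isolated)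
Conditions: t-BuLi, THF, −78 to 0 °C; Me2CuLi (from MeLi and CuBr·SMe2), Et2O/Me2S, −78 to 20 °C; allyl bromide, −78 to 0 °C; aq NH4Cl
Reagents that add atoms: methyllithium (C[Li]); allyl bromide (C=CCBr)
Why: Copper-mediated 1,2-metallate rearrangement of an α-metallated cyclic enol ether: methyl migrates from copper to C5 with inversion as the ring oxygen leaves, and the alkenylcuprate is allylated with retention, so the allyl group should end cis to the hydroxyethyl chain (Z alkene, the future C6=C7).

Step 2
Reactants: 3 (3Z)-4-methylhepta-3,6-dien-1-ol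
Product: 4 (4Z)-7-iodo-4-methylhepta-1,4-diene
Conditions: I2, PPh3, imidazole, CH2Cl2, 0 °C
Reagents that add atoms: iodine (II)
Why: Appel-type iodination of a primary alcohol under neutral conditions, which should leave the skipped diene and its Z geometry untouched.

Step 3
Reactants: 5 methyl (4S)-2,2-dimethyl-1,3-dioxolane-4-carboxylate
Product: 7 1-[(4S)-2,2-dimethyl-1,3-dioxolan-4-yl]ethan-1-one, via Weinreb amide 6 (not isolated)
Conditions: MeNHOMe·HCl, i-PrMgCl, THF, −20 °C; then MeMgCl, −20 to 0 °C; aq NH4Cl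
Reagents that add atoms: methylmagnesium chloride (C[Mg]Cl)
Why: One-pot Weinreb ketone synthesis; the chelated tetrahedral intermediate prevents over-addition, and the low temperature should keep the α-alkoxy stereocentre (future C2) intact.

Step 4
Reactants: 4 (4Z)-7-iodo-4-methylhepta-1,4-diene; 7 1-[(4S)-2,2-dimethyl-1,3-dioxolan-4-yl]ethan-1-one
Product: 10 (2S,5Z)-2-[(4S)-2,2-dimethyl-1,3-dioxolan-4-yl]-6-methylnona-5,8-dien-2-ol, via alkyllithium 8 (not isolated), via Grignard reagent 9 (not isolated)
Conditions: 4, t-BuLi (2 equiv), Et2O, −78 °C; MgBr2·OEt2; then 7, −78 to −20 °C; aq NH4Cl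
Reagents that add atoms: none
Why: Iodine–lithium exchange and transmetalation give a homoallyl Grignard reagent without scrambling the Z alkene; its addition should follow the Cram chelate model (magnesium bridging the carbonyl and the dioxolane α-oxygen, attack on the face of the α-hydrogen), setting the C3 carbinol syn to the C2 oxygen.

Step 5
Reactants: 10 (2S,5Z)-2-[(4S)-2,2-dimethyl-1,3-dioxolan-4-yl]-6-methylnona-5,8-dien-2-ol
Product: 11 (2S,3S,6Z)-3,7-dimethyldeca-6,9-diene-1,2,3-triol
Conditions: AcOH/H2O/THF (3:1:1), 40 °C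
Reagents that add atoms: none
Why: Acid-catalysed acetonide hydrolysis under conditions too mild to ionise the tertiary alcohol or protonate the trisubstituted alkene.

Step 6
Reactants: 11 (2S,3S,6Z)-3,7-dimethyldeca-6,9-diene-1,2,3-triol
Product: 12 (2S,3S,6Z)-3,7-dimethyl-1,2-bis(triethylsilyloxy)deca-6,9-dien-3-ol
Conditions: Et3SiCl (2.1 equiv), imidazole, DMF, 0 °C
Reagents that add atoms: chlorotriethylsilane (CC[Si](Cl)(CC)CC)
Why: Silyl ether formation at the primary and secondary hydroxyl groups; the hindered tertiary C3 hydroxyl should not react with the chlorosilane.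

Step 7
Reactants: 12 (2S,3S,6Z)-3,7-dimethyl-1,2-bis(triethylsilyloxy)deca-6,9-dien-3-ol
Product: 13 (2R,3S,6Z)-3-hydroxy-3,7-dimethyl-2-(triethylsilyloxy)deca-6,9-dienal
Conditions: (COCl)2, DMSO, CH2Cl2, −78 to −30 °C; Et3N, −78 to 0 °C
Reagents that add atoms: none
Why: Swern oxidation applied directly to the silyl ether: the activated sulfoxide cleaves and oxidises the primary triethylsilyl ether selectively, the secondary silyl ether and tertiary alcohol survive, and the cold basic step should not epimerise C2.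

Step 8
Reactants: 14 diethyl (2-oxobutyl)phosphonate; 15 acrolein
Product: 16 4-(diethoxyphosphoryl)-5-oxoheptanal
Conditions: DBU (5 mol%), THF, −20 to 0 °C
Reagents that add atoms: none
Why: Base-catalysed Michael addition of the phosphonate-stabilised ketone enolate to acrolein; catalytic base and one equivalent of acceptor should stop at mono-addition.

Step 9
Reactants: 16 4-(diethoxyphosphoryl)-5-oxoheptanal
Product: 17 diethyl (7-hydroxy-3-oxonon-8-en-4-yl)phosphonate
Conditions: vinylmagnesium bromide (2.1 equiv), THF, −78 °C; aq NH4Cl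
Reagents that add atoms: vinylmagnesium bromide (C=C[Mg]Br)
Why: Grignard 1,2-addition to the aldehyde: the first equivalent deprotonates the β-ketophosphonate, whose enolate masks the ketone, so the second should add only to the aldehyde; the new carbinol centre needs no control.

Step 10
Reactants: 13 (2R,3S,6Z)-3-hydroxy-3,7-dimethyl-2-(triethylsilyloxy)deca-6,9-dienal; 17 diethyl (7-hydroxy-3-oxonon-8-en-4-yl)phosphonate
Product: 18 (4E,6S,7S,10Z)-7-hydroxy-4-(3-hydroxypent-4-en-1-yl)-7,11-dimethyl-6-(triethylsilyloxy)tetradeca-4,10,13-trien-3-one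
Conditions: Ba(OH)2·8H2O, THF/H2O (40:1), 0 to 20 °C
Reagents that add atoms: none
Why: Horner–Wadsworth–Emmons olefination under mild Ba(OH)2 activation, suited to a base-sensitive α-silyloxy aldehyde; reversible addition and syn elimination should give the (E)-enone, with C2 trans to the propanoyl group.

Step 11
Reactants: 18 (4E,6S,7S,10Z)-7-hydroxy-4-(3-hydroxypent-4-en-1-yl)-7,11-dimethyl-6-(triethylsilyloxy)tetradeca-4,10,13-trien-3-one
Product: 19 (4E,6S,7S,10Z)-7-hydroxy-7,11-dimethyl-4-(3-oxopent-4-en-1-yl)-6-(triethylsilyloxy)tetradeca-4,10,13-trien-3-one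
Conditions: Dess–Martin periodinane, NaHCO3, CH2Cl2, 0 °C
Reagents that add atoms: none
Why: Dess–Martin oxidation of the secondary allylic alcohol to the vinyl ketone; the tertiary alcohol, silyl ether and alkenes are inert and the buffer protects the silyl ether.

Step 12
Reactants: 19 (4E,6S,7S,10Z)-7-hydroxy-7,11-dimethyl-4-(3-oxopent-4-en-1-yl)-6-(triethylsilyloxy)tetradeca-4,10,13-trien-3-one
Product: 20 (2E,5Z,9S,10S,11E)-9-hydroxy-5,9-dimethyl-12-propanoyl-10-(triethylsilyloxy)cyclotetradeca-2,5,11-trien-1-one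
Conditions: second-generation Grubbs catalyst (10 mol%), toluene, 1 mM, 80 °C
Reagents that add atoms: none
Why: Ring-closing metathesis between the only two monosubstituted alkenes (the trisubstituted C6=C7 and C1=C14 alkenes are inert) at high dilution; closure to a 14-membered enone should give the conjugated (E)-C9=C10 alkene under thermodynamic control.

Step 13
Reactants: 20 (2E,5Z,9S,10S,11E)-9-hydroxy-5,9-dimethyl-12-propanoyl-10-(triethylsilyloxy)cyclotetradeca-2,5,11-trien-1-one
Product: 23 (1S,2S,3S,6Z,9S,10R,14R)-2,9-epoxy-3-hydroxy-3,7-dimethyl-14-propanoylbicyclo[8.4.0]tetradec-6-en-11-one, via macrocyclic C2 alkoxide 21 (not isolated), via ether-bridged C10 enolate 22 (not isolated)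
Conditions: Bu4NF (1.5 equiv), THF, 2 mM, −20 to 20 °C; aq NH4Cl
Reagents that add atoms: none
Why: Fluoride cleaves the silyl ether and the C2 alkoxide 21 adds across the ring to C9 of the (E)-C9=C10–C11 enone (oxa-Michael); the C10 enolate 22 then adds to C1 of the C1=C14 propanoyl enone (Michael) and the resulting enolate is protonated at C14. The closest known reaction types are the domino oxa-Michael/Michael (formal [3+2]) synthesis of tetrahydrofurans from γ-hydroxy enones and fluoride-triggered transannular Michael cascades of 14-membered bis-enones. The O–C9 bond closes transannularly (an ether bridge that divides the macrocycle into two nine-membered rings), after which the C1–C10 bond closes the tetrahydrofuran 5-exo-trig and, in the same event, the cyclohexanone 6-endo-trig through a 6-(enolendo) enolate, leaving the oxonene and the ten-membered carbocycle as the remnants of the macrocycle. C9 is set by the C3–C8 tether, which only allows the out,out ether bridge (C3 and C8 cis on the new ring); C1 is set by C2 through allylic 1,3-strain (H2 eclipses the enone, C10 attacks anti to the quaternary C3); C10 follows from the (E)-enone geometry and the cis ring fusion that the five-membered ring enforces; and C14 should equilibrate under the basic conditions to the equatorial acyl group trans to C2. The step needs attack by the C2 oxygen rather than the C3 hydroxyl and C–C bond formation before the enolate is quenched: only the C2 oxygen can lead on to a five-membered ring, and because oxa-Michael addition is reversible, unproductive adducts can drain into the irreversible C1–C10 bond formation.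

Step 14
Reactants: 23 (1S,2S,3S,6Z,9S,10R,14R)-2,9-epoxy-3-hydroxy-3,7-dimethyl-14-propanoylbicyclo[8.4.0]tetradec-6-en-11-one
Product: 24 1-[(1R,2S,3S,6Z,9S,10R,11R,14R)-2,9-epoxy-3,11-dihydroxy-3,7,11-trimethylbicyclo[8.4.0]tetradec-6-en-14-yl]propan-1-one
Conditions: CeCl3 (anhydrous), MeMgBr (3 equiv), THF, −78 °C; aq NH4Cl
Reagents that add atoms: methylmagnesium bromide (C[Mg]Br)
Why: Cerium-mediated Grignard addition (low basicity, so no enolisation or β-elimination of the C9 oxygen): the cyclohexanone should react far faster than the α-branched acyclic ketone, which is further masked as its magnesium hemiketal with the C3 alkoxide, and axial attack on the convex face, anti to the axial C9–C10 bond, sets C11 with methyl cis to H10.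

Step 15
Reactants: 24 1-[(1R,2S,3S,6Z,9S,10R,11R,14R)-2,9-epoxy-3,11-dihydroxy-3,7,11-trimethylbicyclo[8.4.0]tetradec-6-en-14-yl]propan-1-one
Product: 26 2-diazo-1-[(1R,2S,3S,6Z,9S,10R,11R,14R)-2,9-epoxy-3,11-dihydroxy-3,7,11-trimethylbicyclo[8.4.0]tetradec-6-en-14-yl]propan-1-one, via α-trifluoroacetyl ketone 25 (not isolated)
Conditions: LiN(SiMe3)2 (3.3 equiv), THF, −78 °C; CF3CO2CH2CF3; aq HCl work-up; then MsN3, Et3N, H2O, MeCN, 20 °C
Reagents that add atoms: methanesulfonyl azide (CS(=O)(=O)N=[N+]=[N-])
Why: Detrifluoroacetylative diazo transfer (Regitz type): kinetic enolisation should occur at the ethyl CH2 and not at the hindered C14 methine, the trifluoroacetyl group activates that carbon for diazo transfer and is lost as the sulfonyl amide; no stereocentre is touched.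

Step 16
Reactants: 26 2-diazo-1-[(1R,2S,3S,6Z,9S,10R,11R,14R)-2,9-epoxy-3,11-dihydroxy-3,7,11-trimethylbicyclo[8.4.0]tetradec-6-en-14-yl]propan-1-one
Product: 28 the C11 alcohol of the target (11-O-debutanoyl 29; 1S,2S,3S,6Z,9S,10R,11R,14R,15R), via ketene 27 (not isolated)
Conditions: hν (300 nm), THF, 5 mM, 20 °C
Reagents that add atoms: none
Why: Photochemical Wolff rearrangement: C14 migrates with retention to the diazo carbon (now C15), the ketene carbon (C17) is captured intramolecularly by the C3 tertiary hydroxyl to close the seven-membered lactone, and the ester enol should be protonated at C15 on the face of H14, anti to C13.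

Step 17
Reactants: 28 the C11 alcohol of the target
Product: 29 CNP0294597.2, (1S,2S,3S,6Z,9S,10R,11R,14R,15R)-11-butanoyloxy-2,9-epoxyeunicell-6-en-17,3-olide
Conditions: (n-PrCO)2O, DMAP, Et3N, CH2Cl2, 40 °C
Reagents that add atoms: butanoic anhydride (CCCC(=O)OC(=O)CCC)
Why: DMAP-catalysed acyl transfer to the only free hydroxyl group, the tertiary C11 alcohol; no stereocentre is touched.

**Compound list**

1 | 2,3-dihydrofuran | C1=COCC1 | starting material
2 | 5-lithio-2,3-dihydrofuran | [Li]C1=CCCO1 | intermediate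
3 | (3Z)-4-methylhepta-3,6-dien-1-ol | OCC/C=C(C)\CC=C | intermediate
4 | (4Z)-7-iodo-4-methylhepta-1,4-diene | ICC/C=C(C)\CC=C | intermediate
5 | methyl (4S)-2,2-dimethyl-1,3-dioxolane-4-carboxylate | COC(=O)[C@@H]1COC(C)(C)O1 | starting material
6 | (4S)-N-methoxy-N,2,2-trimethyl-1,3-dioxolane-4-carboxamide (Weinreb amide) | CON(C)C(=O)[C@@H]1COC(C)(C)O1 | intermediate
7 | 1-[(4S)-2,2-dimethyl-1,3-dioxolan-4-yl]ethan-1-one | CC(=O)[C@@H]1COC(C)(C)O1 | intermediate
8 | [(3Z)-4-methylhepta-3,6-dien-1-yl]lithium | [Li]CC/C=C(C)\CC=C | intermediate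
9 | [(3Z)-4-methylhepta-3,6-dien-1-yl]magnesium bromide | Br[Mg]CC/C=C(C)\CC=C | intermediate
10 | (2S,5Z)-2-[(4S)-2,2-dimethyl-1,3-dioxolan-4-yl]-6-methylnona-5,8-dien-2-ol | C[C@](O)(CC/C=C(C)\CC=C)[C@@H]1COC(C)(C)O1 | intermediate
11 | (2S,3S,6Z)-3,7-dimethyldeca-6,9-diene-1,2,3-triol | C[C@](O)(CC/C=C(C)\CC=C)[C@@H](O)CO | intermediate
12 | (2S,3S,6Z)-3,7-dimethyl-1,2-bis(triethylsilyloxy)deca-6,9-dien-3-ol | C[C@](O)(CC/C=C(C)\CC=C)[C@@H](O[Si](CC)(CC)CC)CO[Si](CC)(CC)CC | intermediate
13 | (2R,3S,6Z)-3-hydroxy-3,7-dimethyl-2-(triethylsilyloxy)deca-6,9-dienal | C[C@](O)(CC/C=C(C)\CC=C)[C@@H](O[Si](CC)(CC)CC)C=O | intermediate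
14 | diethyl (2-oxobutyl)phosphonate | CCC(=O)CP(=O)(OCC)OCC | starting material
15 | acrolein | C=CC=O | starting material
16 | 4-(diethoxyphosphoryl)-5-oxoheptanal | CCC(=O)C(CCC=O)P(=O)(OCC)OCC | intermediate
17 | diethyl (7-hydroxy-3-oxonon-8-en-4-yl)phosphonate | CCC(=O)C(CCC(O)C=C)P(=O)(OCC)OCC | intermediate
18 | (4E,6S,7S,10Z)-7-hydroxy-4-(3-hydroxypent-4-en-1-yl)-7,11-dimethyl-6-(triethylsilyloxy)tetradeca-4,10,13-trien-3-one | C[C@](O)(CC/C=C(C)\CC=C)[C@@H](O[Si](CC)(CC)CC)/C=C(/C(=O)CC)\CCC(O)C=C | intermediate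
19 | (4E,6S,7S,10Z)-7-hydroxy-7,11-dimethyl-4-(3-oxopent-4-en-1-yl)-6-(triethylsilyloxy)tetradeca-4,10,13-trien-3-one | C[C@](O)(CC/C=C(C)\CC=C)[C@@H](O[Si](CC)(CC)CC)/C=C(/C(=O)CC)\CCC(=O)C=C | intermediate
20 | (2E,5Z,9S,10S,11E)-9-hydroxy-5,9-dimethyl-12-propanoyl-10-(triethylsilyloxy)cyclotetradeca-2,5,11-trien-1-one | C[C@]1(O)CC/C=C(C)\C/C=C/C(=O)CC/C(C(=O)CC)=C\[C@@H]1O[Si](CC)(CC)CC | intermediate
21 | tetrabutylammonium C2 alkoxide of the desilylated macrocycle | C[C@]1(O)CC/C=C(C)\C/C=C/C(=O)CC/C(C(=O)CC)=C\[C@@H]1[O-].CCCC[N+](CCCC)(CCCC)CCCC | intermediate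
22 | ether-bridged (O joins C2 and C9) C10=C11 enolate, tetrabutylammonium salt | C[C@]1(O)CC/C=C(C)\C[C@@H]2O[C@H]1/C=C(/C(=O)CC)\CCC([O-])=C2.CCCC[N+](CCCC)(CCCC)CCCC | intermediate
23 | (1S,2S,3S,6Z,9S,10R,14R)-2,9-epoxy-3-hydroxy-3,7-dimethyl-14-propanoylbicyclo[8.4.0]tetradec-6-en-11-one | O=C1CC[C@@H](C(=O)CC)[C@H]3[C@@H]1[C@@H]1C/C(C)=C\CC[C@](C)(O)[C@H]3O1 | intermediate
24 | 1-[(1R,2S,3S,6Z,9S,10R,11R,14R)-2,9-epoxy-3,11-dihydroxy-3,7,11-trimethylbicyclo[8.4.0]tetradec-6-en-14-yl]propan-1-one | O[C@]1(C)CC[C@@H](C(=O)CC)[C@H]3[C@@H]1[C@@H]1C/C(C)=C\CC[C@](C)(O)[C@H]3O1 | intermediate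
25 | 24 bearing a trifluoroacetyl group on the propanoyl α-carbon (1,3-diketone, epimers at that carbon) | O[C@]1(C)CC[C@@H](C(=O)C(C)C(=O)C(F)(F)F)[C@H]3[C@@H]1[C@@H]1C/C(C)=C\CC[C@](C)(O)[C@H]3O1 | intermediate
26 | 2-diazo-1-[(1R,2S,3S,6Z,9S,10R,11R,14R)-2,9-epoxy-3,11-dihydroxy-3,7,11-trimethylbicyclo[8.4.0]tetradec-6-en-14-yl]propan-1-one | O[C@]1(C)CC[C@@H](C(=O)C(C)=[N+]=[N-])[C@H]3[C@@H]1[C@@H]1C/C(C)=C\CC[C@](C)(O)[C@H]3O1 | intermediate
27 | methyl ketene on C14: 2-[(2,9-epoxy-3,11-dihydroxy-3,7,11-trimethylbicyclo[8.4.0]tetradec-6-en-14-yl)]prop-1-en-1-one, ring stereocentres as in 24 | O[C@]1(C)CC[C@@H](C(C)=C=O)[C@H]3[C@@H]1[C@@H]1C/C(C)=C\CC[C@](C)(O)[C@H]3O1 | intermediate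
28 | C11 alcohol of the target, (1S,2S,3S,6Z,9S,10R,11R,14R,15R)-2,9-epoxy-11-hydroxyeunicell-6-en-17,3-olide | O[C@]1(C)CC[C@@H]2[C@H]3[C@@H]1[C@@H]1C/C(C)=C\CC[C@](C)(OC(=O)[C@@H]2C)[C@H]3O1 | intermediate
29 | CNP0294597.2, (1S,2S,3S,6Z,9S,10R,11R,14R,15R)-11-butanoyloxy-2,9-epoxyeunicell-6-en-17,3-olide | CCCC(=O)O[C@]1(C)CC[C@@H]2[C@H]3[C@@H]1[C@@H]1C/C(C)=C\CC[C@](C)(OC(=O)[C@@H]2C)[C@H]3O1 | target

**Step count and risks**

Total step count: 17. Longest linear sequence: 14 steps (steps 1, 2, 4, 5, 6, 7, 10, 11, 12, 13, 14, 15, 16, 17, from 2,3-dihydrofuran).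

Steps most likely to fail:

Step 13. The C2 alkoxide may not reach C9 across the ring before the γ-oxido enone is isomerised by deprotonation at C2, or the ether-bridged enolate may be protonated before the C1–C10 bond forms. The fallback sets out from 20 and splits the cascade into separately activated events. Buffered desilylation (HF·pyridine, THF) should give the diol macrocycle, (2E,5Z,9S,10S,11E)-9,10-dihydroxy-5,9-dimethyl-12-propanoylcyclotetradeca-2,5,11-trien-1-one F1. Acid-catalysed transannular oxa-Michael addition under thermodynamic control (camphorsulfonic acid, CH2Cl2) should give the ether-bridged diketone F2. The C1–C10 bond is then closed by an enamine-mediated intramolecular Michael addition (pyrrolidine, AcOH, THF), in which only the C10 enamine can reach C1. This returns to the route at 23.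

Step 16. The carbene may undergo 1,2-hydride shift to a vinyl ketone or insert into the C3 O–H bond, the tertiary hydroxyl may fail to close the seven-membered ring on the ketene, or protonation at C15 may show poor facial selectivity.

Step 14. Addition may not discriminate between the ring ketone and the propanoyl ketone, or the basic reagent may cause retro-oxa-Michael opening at C9–C10. The fallback sets out from 23 and uses a temporary ring. The C3 hydroxyl and the propanoyl ketone are locked together (MeOH, HC(OMe)3, pyridinium p-toluenesulfonate) as the cyclic mixed methyl ketal F3. MeMgBr/CeCl3 then adds to the only remaining ketone to give the ketal carbinol F4. Mild aqueous acid (AcOH/H2O) releases the hydroxy ketone. This returns to the route at 24.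

Further compounds
F1 | step 13 | (2E,5Z,9S,10S,11E)-9,10-dihydroxy-5,9-dimethyl-12-propanoylcyclotetradeca-2,5,11-trien-1-one | C[C@]1(O)CC/C=C(C)\C/C=C/C(=O)CC/C(C(=O)CC)=C\[C@@H]1O
F2 | step 13 | ether-bridged diketone: oxa-Michael adduct of F1 with O joining C2 and C9 (9S), C10 a CH2 group, the C1=C14 propanoyl enone intact | C[C@]1(O)CC/C=C(C)\C[C@@H]2O[C@H]1/C=C(/C(=O)CC)\CCC(=O)C2
F3 | step 14 | cyclic mixed methyl ketal of 23: six-membered ring C3–O–C(OMe)(Et)–C14, C11 ketone free | O=C1CC[C@@H]2[C@H]3[C@@H]1[C@@H]1C/C(C)=C\CC[C@](C)(OC2(CC)OC)[C@H]3O1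
F4 | step 14 | the same ketal with the C11 methyl carbinol (11R) | O[C@]1(C)CC[C@@H]2[C@H]3[C@@H]1[C@@H]1C/C(C)=C\CC[C@](C)(OC2(CC)OC)[C@H]3O1
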